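**Plan**
1. Retrosynthesis: cut the 2-methylbutanoate C–O bond and the two aryl O–Si bonds, re-epimerise C2, tie the C3 carboxyl carbon back to an oxygen on the benzylic carbon of the C4 arm (γ-lactone), then cut C2–C3.
2. Enabling feature: in the oxolane O1–C2(aryl)–C3(CH2O)–C4(CH2Ar)–C5H2 the C3 and C4 arms are cis, so both fit into one cis-fused γ-lactone; from that lactone C2–C3 is the bond of a 1,5 carbenoid C–H insertion into the ether C2–H.
3. Forward order: lactone ring first (auxiliary aldol and lactonisation), oxolane second (insertion giving a 3,7-dioxabicyclo[3.3.0]octan-8-one), then the lactone is opened by hydrogenolysis.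
4. Finish: acid reduction, C2 equilibration, esterification, desilylation.
5. Stereochemistry: C4 and the temporary benzylic lactone centre come from an (R)-4-benzyloxazolidinone syn-aldol; C3 follows from the obligatory cis ring fusion; C2 forms kinetically with aryl cis to the carbonyl and is inverted thermodynamically after the bicycle is opened; the side-chain centre comes from (R)-2-methylbutanoic acid.

Key step: step 10

Abbreviation in names: Ar = 3-methoxy-4-[tri(propan-2-yl)silyloxy]phenyl; ArCH2 = the corresponding benzyl group.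

Remark on the chemistry: dirhodium tetracarboxylate carbenoids insert into benzyl ether C–H bonds with the aryl group turned away from the ligand wall, which leaves it cis to the carbonyl group on the carbenoid carbon. The bicycle is therefore planned with the C2 aryl group on its concave face, and C2 is inverted in step 13 once the lactone bridge is gone.

Remark on the chemistry: both phenols are carried as triisopropylsilyl ethers, which should outlast LiOH/H2O2 and LiN(SiMe3)2; the succinate unit is taken from commercial methyl 4-chloro-4-oxobutanoate.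

**Step 1**
Reactants: 1 (R)-4-benzyl-2-oxazolidinone; 2 methyl 4-chloro-4-oxobutanoate
Product: 3 methyl 4-[(4R)-4-benzyl-2-oxo-1,3-oxazolidin-3-yl]-4-oxobutanoate
Conditions: n-BuLi, THF, −78 °C; then 2, −78 → 0 °C
Reagents that add atoms: none
Why: N-acylation of the lithiated oxazolidinone by the acid chloride gives the imide; the methyl ester is inert at this temperature and the auxiliary centre is not involved.

**Step 2**
Reactants: 4 vanillin
Product: 5 3-methoxy-4-[tri(propan-2-yl)silyloxy]benzaldehyde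
Conditions: i-Pr3SiCl, imidazole, DMF, rt
Reagents that add atoms: chlorotri(propan-2-yl)silane CC(C)[Si](Cl)(C(C)C)C(C)C
Why: imidazole-promoted O-silylation of a phenol; the bulky silyl ether is chosen for its resistance to the basic steps ahead.

**Step 3**
Reactants: 3 methyl 4-[(4R)-4-benzyl-2-oxo-1,3-oxazolidin-3-yl]-4-oxobutanoate; 5 3-methoxy-4-[tri(propan-2-yl)silyloxy]benzaldehyde
Product: 7 (4R)-4-benzyl-3-{[(2R,3R)-2-Ar-5-oxooxolan-3-yl]carbonyl}-1,3-oxazolidin-2-one, via syn-aldol adduct 6 (not isolated)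
Conditions: Bu2BOTf, i-Pr2NEt, CH2Cl2, 0 °C; 5, −78 → 0 °C; pH 7 buffer, MeOH, H2O2; then PPTS (cat.), CH2Cl2, rt
Reagents that add atoms: none
Why: Evans syn-aldol through the Z-boron enolate in a Zimmerman–Traxler chair sets both new centres (R,R) under control of the (R)-auxiliary; the benzylic hydroxyl then closes onto the methyl ester (5-exo-trig lactonisation, loss of methanol), and the syn relationship places aryl and acyl groups trans on the lactone.

**Step 4**
Reactants: 7 (4R)-4-benzyl-3-{[(2R,3R)-2-Ar-5-oxooxolan-3-yl]carbonyl}-1,3-oxazolidin-2-one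
Product: 9 (2R,3R)-2-Ar-5-oxooxolane-3-carboxylic acid, via peroxy acid 8 (not isolated)
Conditions: LiOH, H2O2, THF/H2O, 0 °C; Na2SO3 (aq); HCl to pH 2
Reagents that add atoms: hydrogen peroxide OO (supplies the hydroxyl oxygen of the carboxyl group by way of 8)
Why: LiOOH cleavage of the N-acyloxazolidinone at the exocyclic carbonyl, sulfite reduction of the peroxy acid, and re-closure on acidification of any lactone opened by hydroxide; the α-centre should not epimerise at 0 °C and the auxiliary is recovered.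

**Step 5**
Reactants: 9 (2R,3R)-2-Ar-5-oxooxolane-3-carboxylic acid
Product: 10 (4S,5R)-4-(hydroxymethyl)-5-Ar-oxolan-2-one
Conditions: BH3·SMe2, THF, 0 °C → rt; MeOH
Reagents that add atoms: none
Why: chemoselective borane reduction of a carboxylic acid (through the acyloxyborane) beside a lactone; the neutral medium avoids translactonisation of the hydroxymethyl lactone.

**Step 6**
Reactants: 5 3-methoxy-4-[tri(propan-2-yl)silyloxy]benzaldehyde
Product: 11 {3-methoxy-4-[tri(propan-2-yl)silyloxy]phenyl}methanol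
Conditions: NaBH4, MeOH, 0 °C
Reagents that add atoms: none
Why: borohydride reduction of an aromatic aldehyde; the aryl silyl ether is stable to brief exposure at 0 °C.

**Step 7**
Reactants: 11 {3-methoxy-4-[tri(propan-2-yl)silyloxy]phenyl}methanol
Product: 12 3-methoxy-4-[tri(propan-2-yl)silyloxy]benzyl 2,2,2-trichloroacetimidate
Conditions: Cl3CCN, DBU (cat.), CH2Cl2, 0 °C; used crude
Reagents that add atoms: trichloroacetonitrile N#CC(Cl)(Cl)Cl
Why: base-catalysed addition of the alcohol to the nitrile, the standard preparation of benzylic trichloroacetimidates; the electron-rich imidate is not stored.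

**Step 8**
Reactants: 10 (4S,5R)-4-(hydroxymethyl)-5-Ar-oxolan-2-one; 12 3-methoxy-4-[tri(propan-2-yl)silyloxy]benzyl 2,2,2-trichloroacetimidate
Product: 13 (4S,5R)-5-Ar-4-[(ArCH2O)methyl]oxolan-2-one
Conditions: CSA (cat.), CH2Cl2, 0 °C → rt
Reagents that add atoms: none
Why: acid-catalysed trichloroacetimidate benzylation (SN1 through the electron-rich benzyl cation), used because the basic conditions of a Williamson etherification would provoke translactonisation or retro-aldol cleavage of 10.

**Step 9**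
Reactants: 13 (4S,5R)-5-Ar-4-[(ArCH2O)methyl]oxolan-2-one
Product: 15 (4S,5R)-3-diazo-5-Ar-4-[(ArCH2O)methyl]oxolan-2-one, via trifluoroacetyl lactone 14 (not isolated)
Conditions: LiN(SiMe3)2, THF, −78 °C; CF3CO2CH2CF3; HCl (aq) work-up; then MsN3, Et3N, H2O, MeCN, rt
Reagents that add atoms: methanesulfonyl azide CS(=O)(=O)N=[N+]=[N-] (the two diazo nitrogen atoms of 15); 2,2,2-trifluoroethyl trifluoroacetate O=C(OCC(F)(F)F)C(F)(F)F (trifluoroacetyl group of 14 only)
Why: detrifluoroacetylative diazo transfer: Claisen acylation of the lactone enolate activates C3 for Regitz-type diazo transfer, and the triazoline fragments with loss of the trifluoroacetyl group as the N-sulfonyl amide; C4 and C5 are not touched.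

**Step 10**
Reactants: 15 (4S,5R)-3-diazo-5-Ar-4-[(ArCH2O)methyl]oxolan-2-one
Product: 16 (1R,2S,5S,6R)-2,6-bis(Ar)-3,7-dioxabicyclo[3.3.0]octan-8-one (cis-fused; 2-aryl on the concave face cis to C8; 6-aryl on the convex face)
Conditions: Rh2(OAc)4 (2 mol %), CH2Cl2, reflux, slow addition of 15
Reagents that add atoms: none
Why: Rh2(OAc)4 expels N2 from the diazo lactone to give an electrophilic divalent-rhodium carbenoid at C3, which takes the ether-activated benzylic C–H bond five atoms away through a concerted, hydride-transfer-like three-centre transition state; the closest known reaction type is the dirhodium-catalysed C–H insertion of α-diazo-γ-butyrolactones into benzyl ethers to give furofuranones. The oxolane closes by 1,5-insertion across the C4–CH2–O tether, forming the C2–C3 bond of the target (C1–C2 of the bicycle). Bridgehead C1 (C3 of the target) can only arise cis to the C5 arm, because two five-membered rings cannot be trans-fused here, so its configuration is relayed from the aldol-derived C5 (C4 of the target). At C2 the aryl group is expected on the concave face, cis to the lactone carbonyl, because it turns away from the carboxylate ligands in the transition state; this is the epimer of what the target needs and is corrected in step 13, where any convex epimer formed alongside converges as well. The step needs 1,5-insertion to win over 1,2-hydride shift to the butenolide, over attack on the arenes and over carbenoid dimerisation; the oxygen lone pair and the electron-rich aryl group make the benzylic C–H bond the most hydridic one in reach, and slow addition keeps the carbenoid concentration low.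

**Step 11**
Reactants: 16 (1R,2S,5S,6R)-2,6-bis(Ar)-3,7-dioxabicyclo[3.3.0]octan-8-one
Product: 17 (2S,3R,4S)-2-Ar-4-(ArCH2)oxolane-3-carboxylic acid (all-cis)
Conditions: H2 (1 atm), Pd/C, EtOAc/AcOH, rt; stopped when 16 is consumed
Reagents that add atoms: none
Why: hydrogenolysis of a benzylic C–O bond; the acyloxy oxygen of the lactone is a much better leaving group on palladium than the ring ether oxygen at C2, so the lactone bond should cleave first, erasing the auxiliary benzylic centre and releasing the benzyl arm and the C3 carboxyl while C2, C3 and C4 stay as they are.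

**Step 12**
Reactants: 17 (2S,3R,4S)-2-Ar-4-(ArCH2)oxolane-3-carboxylic acid
Product: 18 [(2S,3S,4S)-2-Ar-4-(ArCH2)oxolan-3-yl]methanol (all-cis)
Conditions: BH3·SMe2, THF, 0 °C → rt; MeOH
Reagents that add atoms: none
Why: borane reduction of the carboxylic acid to the primary alcohol; aryl silyl ethers and the benzylic ring ether are inert to borane.

**Step 13**
Reactants: 18 [(2S,3S,4S)-2-Ar-4-(ArCH2)oxolan-3-yl]methanol
Product: 19 [(2R,3S,4S)-2-Ar-4-(ArCH2)oxolan-3-yl]methanol (2,3-trans; 3,4-cis)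
Conditions: BF3·OEt2 (0.2 equiv), CH2Cl2, −40 → −10 °C; NaHCO3 (aq)
Reagents that add atoms: none
Why: Lewis-acid epimerisation of a 2-aryloxolane: reversible SN1 opening of C2–O1 to the p-silyloxybenzyl cation and re-closure by the C5 oxygen equilibrates C2 alone; the all-cis isomer, with the C3 arm wedged between two cis neighbours, should drain into the 2,3-trans isomer, and C3 and C4 take no part.

**Step 14**
Reactants: 19 [(2R,3S,4S)-2-Ar-4-(ArCH2)oxolan-3-yl]methanol; 20 (R)-2-methylbutanoic acid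
Product: 21 [(2R,3S,4S)-2-Ar-4-(ArCH2)oxolan-3-yl]methyl (2R)-2-methylbutanoate
Conditions: EDC·HCl, DMAP (cat.), CH2Cl2, 0 °C → rt
Reagents that add atoms: none
Why: Steglich esterification of the primary alcohol; a low DMAP loading at 0 °C should keep the α-centre of the acid from racemising.

**Step 15**
Reactants: 21 [(2R,3S,4S)-2-Ar-4-(ArCH2)oxolan-3-yl]methyl (2R)-2-methylbutanoate
Product: 22 [(2R,3S,4S)-2-(4-hydroxy-3-methoxyphenyl)-4-(4-hydroxy-3-methoxybenzyl)oxolan-3-yl]methyl (2R)-2-methylbutanoate (CNP0315069.1)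
Conditions: Bu4NF, AcOH, THF, 0 °C
Reagents that add atoms: none
Why: fluoride cleavage of both aryl silyl ethers; acetic acid protonates the phenoxides at once, so neither the ester nor the C2 benzylic ether (which a free p-phenoxide could open through a quinone methide) should be disturbed.

**Compound list**
1 | (R)-4-benzyl-2-oxazolidinone | O=C1N[C@H](Cc2ccccc2)CO1 | starting material
2 | methyl 4-chloro-4-oxobutanoate | COC(=O)CCC(Cl)=O | starting material
3 | methyl 4-[(4R)-4-benzyl-2-oxo-1,3-oxazolidin-3-yl]-4-oxobutanoate | COC(=O)CCC(=O)N1[C@H](Cc2ccccc2)COC1=O | intermediate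
4 | vanillin | O=Cc1ccc(O)c(OC)c1 | starting material
5 | 3-methoxy-4-[tri(propan-2-yl)silyloxy]benzaldehyde | O=Cc1ccc(O[Si](C(C)C)(C(C)C)C(C)C)c(OC)c1 | intermediate
6 | methyl (3R)-4-[(4R)-4-benzyl-2-oxo-1,3-oxazolidin-3-yl]-3-[(R)-hydroxy(Ar)methyl]-4-oxobutanoate (syn-aldol adduct) | O=C1OC[C@@H](Cc2ccccc2)N1C(=O)[C@H](CC(=O)OC)[C@@H](O)c3ccc(O[Si](C(C)C)(C(C)C)C(C)C)c(OC)c3 | intermediate (not isolated)
7 | (4R)-4-benzyl-3-{[(2R,3R)-2-Ar-5-oxooxolan-3-yl]carbonyl}-1,3-oxazolidin-2-one (trans lactone) | O=C1O[C@@H](c2ccc(O[Si](C(C)C)(C(C)C)C(C)C)c(OC)c2)[C@H](C(=O)N3C(=O)OC[C@H]3Cc4ccccc4)C1 | intermediate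
8 | (2R,3R)-2-Ar-5-oxooxolane-3-carboperoxoic acid | O=C1O[C@@H](c2ccc(O[Si](C(C)C)(C(C)C)C(C)C)c(OC)c2)[C@H](C(=O)OO)C1 | intermediate (not isolated)
9 | (2R,3R)-2-Ar-5-oxooxolane-3-carboxylic acid | O=C1O[C@@H](c2ccc(O[Si](C(C)C)(C(C)C)C(C)C)c(OC)c2)[C@H](C(=O)O)C1 | intermediate
10 | (4S,5R)-4-(hydroxymethyl)-5-Ar-oxolan-2-one | O=C1O[C@@H](c2ccc(O[Si](C(C)C)(C(C)C)C(C)C)c(OC)c2)[C@H](CO)C1 | intermediate
11 | {3-methoxy-4-[tri(propan-2-yl)silyloxy]phenyl}methanol | OCc1ccc(O[Si](C(C)C)(C(C)C)C(C)C)c(OC)c1 | intermediate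
12 | 3-methoxy-4-[tri(propan-2-yl)silyloxy]benzyl 2,2,2-trichloroacetimidate | N=C(OCc1ccc(O[Si](C(C)C)(C(C)C)C(C)C)c(OC)c1)C(Cl)(Cl)Cl | intermediate
13 | (4S,5R)-5-Ar-4-[(ArCH2O)methyl]oxolan-2-one | O=C1O[C@@H](c2ccc(O[Si](C(C)C)(C(C)C)C(C)C)c(OC)c2)[C@H](COCc2ccc(O[Si](C(C)C)(C(C)C)C(C)C)c(OC)c2)C1 | intermediate
14 | (4S,5R)-5-Ar-4-[(ArCH2O)methyl]-3-(trifluoroacetyl)oxolan-2-one (C3 epimers and enol) | O=C1O[C@@H](c2ccc(O[Si](C(C)C)(C(C)C)C(C)C)c(OC)c2)[C@H](COCc2ccc(O[Si](C(C)C)(C(C)C)C(C)C)c(OC)c2)C1C(=O)C(F)(F)F | intermediate (not isolated)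
15 | (4S,5R)-3-diazo-5-Ar-4-[(ArCH2O)methyl]oxolan-2-one | O=C1O[C@@H](c2ccc(O[Si](C(C)C)(C(C)C)C(C)C)c(OC)c2)[C@H](COCc2ccc(O[Si](C(C)C)(C(C)C)C(C)C)c(OC)c2)C1=[N+]=[N-] | intermediate
16 | (1R,2S,5S,6R)-2,6-bis(Ar)-3,7-dioxabicyclo[3.3.0]octan-8-one | O=C1O[C@@H](c3ccc(O[Si](C(C)C)(C(C)C)C(C)C)c(OC)c3)[C@@H]2CO[C@H](c3ccc(O[Si](C(C)C)(C(C)C)C(C)C)c(OC)c3)[C@H]12 | intermediate
17 | (2S,3R,4S)-2-Ar-4-(ArCH2)oxolane-3-carboxylic acid | OC(=O)[C@@H]1[C@H](Cc2ccc(O[Si](C(C)C)(C(C)C)C(C)C)c(OC)c2)CO[C@@H]1c1ccc(O[Si](C(C)C)(C(C)C)C(C)C)c(OC)c1 | intermediate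
18 | [(2S,3S,4S)-2-Ar-4-(ArCH2)oxolan-3-yl]methanol | OC[C@@H]1[C@H](Cc2ccc(O[Si](C(C)C)(C(C)C)C(C)C)c(OC)c2)CO[C@@H]1c1ccc(O[Si](C(C)C)(C(C)C)C(C)C)c(OC)c1 | intermediate
19 | [(2R,3S,4S)-2-Ar-4-(ArCH2)oxolan-3-yl]methanol | OC[C@@H]1[C@H](Cc2ccc(O[Si](C(C)C)(C(C)C)C(C)C)c(OC)c2)CO[C@H]1c1ccc(O[Si](C(C)C)(C(C)C)C(C)C)c(OC)c1 | intermediate
20 | (R)-2-methylbutanoic acid | CC[C@@H](C)C(=O)O | starting material
21 | [(2R,3S,4S)-2-Ar-4-(ArCH2)oxolan-3-yl]methyl (2R)-2-methylbutanoate | CC[C@@H](C)C(=O)OC[C@@H]1[C@H](Cc2ccc(O[Si](C(C)C)(C(C)C)C(C)C)c(OC)c2)CO[C@H]1c1ccc(O[Si](C(C)C)(C(C)C)C(C)C)c(OC)c1 | intermediate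
22 | [(2R,3S,4S)-2-(4-hydroxy-3-methoxyphenyl)-4-(4-hydroxy-3-methoxybenzyl)oxolan-3-yl]methyl (2R)-2-methylbutanoate | CC[C@@H](C)C(=O)OC[C@@H]1[C@H](Cc2ccc(O)c(OC)c2)CO[C@H]1c1ccc(O)c(OC)c1 | target

**Totals**
Total steps: 15. Longest linear sequence: 12 steps (1, 3, 4, 5, 8, 9, 10, 11, 12, 13, 14, 15).

**Steps most likely to fail**

Step 10. The carbenoid may be diverted before it reaches the benzylic C–H bond: 1,2-hydride migration from C4 would give a butenolide and destroy the C4 centre, and addition to an electron-rich arene or dimerisation would consume the diazo compound. The fallback sets out from 14, kept after the acidic work-up of step 9 instead of being treated with the azide. It forms the same C–C bond by oxidation of the ether rather than by a carbenoid. DDQ with 2,6-dichloropyridine and LiClO4 in 1,2-dichloroethane should oxidise the electron-rich benzyl ether to its oxocarbenium ion, which the enol of the trifluoroacetyl lactone captures (intramolecular cross-dehydrogenative coupling, cis-fused five-membered ring) to give (1R,2R,5S,6R)-2,6-bis(Ar)-1-(trifluoroacetyl)-3,7-dioxabicyclo[3.3.0]octan-8-one F1. Et3N and water in MeCN then cleave the trifluoroacetyl group (retro-Claisen), and protonation at the bridgehead can only give the cis-fused bicycle, which returns the route to 16. The aryl group is expected concave as in 16, the kinetic outcome of oxocarbenium closures onto this bicycle, and C2 is in any case reset in step 13.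

Step 11. Hydrogenolysis may fail to discriminate between the two benzylic C–O bonds: the ring ether at C2 may cleave with or after the lactone bond, or neither may cleave without stronger acid. The fallback sets out from 16 and removes the lactone oxygen by a radical path that cannot touch the ring ether.
- LiBH4 in THF reduces the lactone to [(2S,3S,4S)-2-Ar-4-[(R)-hydroxy(Ar)methyl]oxolan-3-yl]methanol F2.
- t-BuMe2SiCl and imidazole silylate the primary hydroxyl selectively to the mono-silyl ether F3.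
- NaH, CS2 and MeI convert the benzylic alcohol into the S-methyl xanthate F4.
- Bu3SnH and AIBN in toluene at 90 °C (Barton–McCombie deoxygenation) give the deoxygenated silyl ether F5.
- PPTS in MeOH removes the alkyl silyl ether while the aryl silyl ethers stay, which returns the route to 18.

Step 13. The benzylic cation needed for equilibration may be trapped irreversibly by the electron-rich ring of the C4 benzyl group (Friedel–Crafts closure to an aryltetralin) before ring re-closure has inverted C2. The fallback sets out from 16 and moves the equilibration to the bicycle, where the C2 cation cannot reach the C6 aryl ring because the two lie on opposite faces of the lactone. BF3·OEt2 (cat.) in CH2Cl2 should interconvert 16 and its convex-face epimer, (1R,2R,5S,6R)-2,6-bis(Ar)-3,7-dioxabicyclo[3.3.0]octan-8-one F6. The two epimers are expected to be close in energy, so F6 is separated and recovered 16 is resubmitted. F6 is hydrogenolysed under the conditions of step 11 to (2R,3R,4S)-2-Ar-4-(ArCH2)oxolane-3-carboxylic acid F7, and BH3·SMe2 as in step 12 returns the route to 19.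

**Further compounds**
F1 | step 10 | (1R,2R,5S,6R)-2,6-bis(Ar)-1-(trifluoroacetyl)-3,7-dioxabicyclo[3.3.0]octan-8-one | O=C1O[C@@H](c3ccc(O[Si](C(C)C)(C(C)C)C(C)C)c(OC)c3)[C@@H]2CO[C@H](c3ccc(O[Si](C(C)C)(C(C)C)C(C)C)c(OC)c3)[C@]12C(=O)C(F)(F)F
F2 | step 11 | [(2S,3S,4S)-2-Ar-4-[(R)-hydroxy(Ar)methyl]oxolan-3-yl]methanol | OC[C@@H]1[C@H]([C@@H](O)c2ccc(O[Si](C(C)C)(C(C)C)C(C)C)c(OC)c2)CO[C@@H]1c1ccc(O[Si](C(C)C)(C(C)C)C(C)C)c(OC)c1
F3 | step 11 | (R)-Ar{(3S,4S,5S)-5-Ar-4-[(tert-butyldimethylsilyloxy)methyl]oxolan-3-yl}methanol | CC(C)(C)[Si](C)(C)OC[C@@H]1[C@H]([C@@H](O)c2ccc(O[Si](C(C)C)(C(C)C)C(C)C)c(OC)c2)CO[C@@H]1c1ccc(O[Si](C(C)C)(C(C)C)C(C)C)c(OC)c1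
F4 | step 11 | O-[(R)-Ar{(3S,4S,5S)-5-Ar-4-[(tert-butyldimethylsilyloxy)methyl]oxolan-3-yl}methyl] S-methyl dithiocarbonate | CC(C)(C)[Si](C)(C)OC[C@@H]1[C@H]([C@@H](OC(=S)SC)c2ccc(O[Si](C(C)C)(C(C)C)C(C)C)c(OC)c2)CO[C@@H]1c1ccc(O[Si](C(C)C)(C(C)C)C(C)C)c(OC)c1
F5 | step 11 | tert-butyl{[(2S,3S,4S)-2-Ar-4-(ArCH2)oxolan-3-yl]methoxy}dimethylsilane | CC(C)(C)[Si](C)(C)OC[C@@H]1[C@H](Cc2ccc(O[Si](C(C)C)(C(C)C)C(C)C)c(OC)c2)CO[C@@H]1c1ccc(O[Si](C(C)C)(C(C)C)C(C)C)c(OC)c1
F6 | step 13 | (1R,2R,5S,6R)-2,6-bis(Ar)-3,7-dioxabicyclo[3.3.0]octan-8-one | O=C1O[C@@H](c3ccc(O[Si](C(C)C)(C(C)C)C(C)C)c(OC)c3)[C@@H]2CO[C@@H](c3ccc(O[Si](C(C)C)(C(C)C)C(C)C)c(OC)c3)[C@H]12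
F7 | step 13 | (2R,3R,4S)-2-Ar-4-(ArCH2)oxolane-3-carboxylic acid | OC(=O)[C@@H]1[C@H](Cc2ccc(O[Si](C(C)C)(C(C)C)C(C)C)c(OC)c2)CO[C@H]1c1ccc(O[Si](C(C)C)(C(C)C)C(C)C)c(OC)c1
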